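The seven-membered ring (C3a–C4–C5–C6–C7–C8–C8a) is cut at C7, its only carbon without substituent or stereocentre, flanked by oxygenated C8 and methyl-bearing C6. Because C8a is quaternary, a C8 ketone enolises only towards C6. One telescoped operation therefore inserts C7 into a cis-hydrindanone: methylene transfer to the C6=C8 silyl enol ether forms C6–C7 and C7–C8, FeCl3 cleaves the old C6–C8 bond, and elimination leaves the 6-methylcyclohept-6-en-8-one. The precursor is a cis-fused hydrindane carrying the trimethylsilyl enol ether, the C4 anisoate, the C8a methyl and a triethylsilyl-protected C3 isopropyl carbinol, with all stereocentres in place.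

Key step: step 11

Remark on labels: atom labels C1–C8a are those of the target azulene and are used for every intermediate; in the systematic indene names, C7 and C7a correspond to C8 and C8a.
Remark on chemistry: the C6 centre next to the C8 ketone is carried as an epimeric mixture (compounds 2 and 6 to 14) and is left unspecified in the SMILES, because it becomes trigonal in 15.
Remark on design: the iso­propyl group and the six-membered ring lie on the same face of the cyclopentane, so the small groups (C3a–H, C3–OH) are added last from the open α face, and the C3 oxygen is capped as a triethylsilyl ether rather than a trimethylsilyl ether.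

Step 1
Reactants: 1 7-methyl-1,4-dioxaspiro[4.5]decan-8-one
Product: 2 7,9-dimethyl-1,4-dioxaspiro[4.5]decan-8-one (cis/trans mixture)
Conditions: LiN(iPr)2, THF, −78 °C; MeI, −78 → 0 °C
Reagents that add atoms: iodomethane, CI
Why: Kinetic enolate alkylation: LiN(iPr)2 removes a proton from the unsubstituted α-methylene and the enolate is methylated there (SN2), the new C6 centre being epimerisable and deliberately left uncontrolled because it becomes trigonal in 15.

Step 2
Reactants: 2 7,9-dimethyl-1,4-dioxaspiro[4.5]decan-8-one; 3 (S)-1-phenylethylamine; 4 4-methylpent-1-en-3-one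
Product: 6 (7S)-7,9-dimethyl-7-(4-methyl-3-oxopentyl)-1,4-dioxaspiro[4.5]decan-8-one, via ketimine 5 (not isolated)
Conditions: TsOH (cat.), toluene, reflux (Dean–Stark); then THF, 40 °C; then 10% aq. AcOH, 20 °C
Reagents that add atoms: water, O
Why: Auxiliary-controlled Michael addition of a chiral ketimine (deracemising alkylation through the more substituted secondary enamine tautomer): enone 4 is engaged in a compact, aza-ene-like transition state on the enamine face away from the phenyl group of the (S)-auxiliary, which should set the quaternary C8a centre as S, and mild acid then releases the ketone and the amine.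

Step 3
Reactants: 6 (7S)-7,9-dimethyl-7-(4-methyl-3-oxopentyl)-1,4-dioxaspiro[4.5]decan-8-one
Product: 7 (2Z)-1-[(7S)-7,9-dimethyl-8-oxo-1,4-dioxaspiro[4.5]decan-7-yl]-4-methylpent-2-en-3-yl trifluoromethanesulfonate
Conditions: KN(SiMe3)2, THF, −78 °C; PhNTf2, −78 → 0 °C
Reagents that add atoms: N-phenylbis(trifluoromethanesulfonimide), O=S(=O)(N(c1ccccc1)S(=O)(=O)C(F)(F)F)C(F)(F)F
Why: Kinetic enolisation and O-sulfonylation (enol triflate formation): the amide base attacks the unhindered C2 methylene of the side-chain ketone rather than the lone, hindered C6 methine of the ring ketone, the bulky isopropyl group favours the Z(O)-enolate, and PhNTf2 traps it as the (Z)-triflate needed for ring closure.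

Step 4
Reactants: 7 (2Z)-1-[(7S)-7,9-dimethyl-8-oxo-1,4-dioxaspiro[4.5]decan-7-yl]-4-methylpent-2-en-3-yl trifluoromethanesulfonate
Product: 8 (2Z)-1-[(1S)-1,3-dimethyl-2,5-dioxocyclohexyl]-4-methylpent-2-en-3-yl trifluoromethanesulfonate
Conditions: 1 M HCl, THF, 20 °C
Reagents that add atoms: water, O
Why: Acid-catalysed acetal hydrolysis unveils the C4 ketone while the enol triflate and the C8 ketone are inert to dilute aqueous acid at room temperature.

Step 5
Reactants: 8 (2Z)-1-[(1S)-1,3-dimethyl-2,5-dioxocyclohexyl]-4-methylpent-2-en-3-yl trifluoromethanesulfonate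
Product: 9 (3aR,7aS)-6,7a-dimethyl-3-(propan-2-yl)-3a,5,6,7a-tetrahydro-1H-indene-4,7-dione (cis-fused)
Conditions: Pd(PPh3)4 (cat.), KOt-Bu, THF, 0 → 20 °C
Reagents that add atoms: none
Why: Palladium-catalysed intramolecular α-alkenylation of a ketone enolate (cyclopentene annulation): zerovalent palladium inserts into the alkenyl triflate, the C4 enolate binds through C3a and reductive elimination forms C3–C3a by way of a six-membered palladacycle, which can only deliver the cis ring fusion (C3a–H on the face of the C8a methyl) and favours the fused five-membered ring over bridging through the C6 methine of the C8 ketone.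

Step 6
Reactants: 9 (3aR,7aS)-6,7a-dimethyl-3-(propan-2-yl)-3a,5,6,7a-tetrahydro-1H-indene-4,7-dione
Product: 10 (3R,3aS,7aS)-3-hydroxy-6,7a-dimethyl-3-(propan-2-yl)hexahydro-1H-indene-4,7-dione
Conditions: Co(acac)2 (cat.), PhSiH3, O2 (1 atm), THF, 20 °C; aq. Na2S2O3; used crude
Reagents that add atoms: dioxygen, O=O
Why: Mukaiyama hydration (metal-hydride hydrogen-atom transfer): a cobalt hydride delivers a hydrogen atom to C2 and the resulting tertiary C3 radical captures O2 on the convex α face of the cis-hydrindane, anti to the C3a–C4 bond, so the hydroxyl becomes cis to C3a–H (3R) and the isopropyl group is pushed to the β face, the isolated ketones being untouched.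

Step 7
Reactants: 10 (3R,3aS,7aS)-3-hydroxy-6,7a-dimethyl-3-(propan-2-yl)hexahydro-1H-indene-4,7-dione
Product: 11 (3R,3aR,4S,7aS)-3,4-dihydroxy-6,7a-dimethyl-3-(propan-2-yl)octahydro-7H-inden-7-one
Conditions: Me4NBH(OAc)3, MeCN/AcOH, −30 °C
Reagents that add atoms: none
Why: Evans–Saksena hydroxyl-directed reduction: the C3 hydroxyl exchanges onto boron and hydride is delivered internally to the α face of the C4 carbonyl, giving the anti-1,3-diol with the new hydroxyl β (4S), while the hindered C8 ketone, which has no directing hydroxyl, is inert to triacetoxyborohydride.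

Step 8
Reactants: 11 (3R,3aR,4S,7aS)-3,4-dihydroxy-6,7a-dimethyl-3-(propan-2-yl)octahydro-7H-inden-7-one; 12 4-methoxybenzoyl chloride
Product: 13 (3R,3aR,4S,7aS)-3-hydroxy-6,7a-dimethyl-7-oxo-3-(propan-2-yl)octahydro-1H-inden-4-yl 4-methoxybenzoate
Conditions: pyridine, DMAP (cat.), CH2Cl2, 0 → 20 °C
Reagents that add atoms: none
Why: DMAP-catalysed acylation (nucleophilic acyl substitution) takes place only at the secondary C4 hydroxyl because the tertiary C3 hydroxyl flanked by isopropyl and the ring fusion is not acylated under these conditions.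

Step 9
Reactants: 13 (3R,3aR,4S,7aS)-3-hydroxy-6,7a-dimethyl-7-oxo-3-(propan-2-yl)octahydro-1H-inden-4-yl 4-methoxybenzoate
Product: 14 (3R,3aR,4S,7aS)-6,7a-dimethyl-7-oxo-3-(propan-2-yl)-3-[(triethylsilyl)oxy]octahydro-1H-inden-4-yl 4-methoxybenzoate
Conditions: Et3SiOTf, 2,6-lutidine, CH2Cl2, −78 → 0 °C
Reagents that add atoms: triethylsilyl trifluoromethanesulfonate, CC[Si](CC)(CC)OS(=O)(=O)C(F)(F)F
Why: Silyl ether formation with a silyl triflate and a hindered base caps the tertiary alcohol with a triethylsilyl group that, unlike a trimethylsilyl ether, should survive the Lewis-acidic ring expansion and still yield to fluoride at the end.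

Step 10
Reactants: 14 (3R,3aR,4S,7aS)-6,7a-dimethyl-7-oxo-3-(propan-2-yl)-3-[(triethylsilyl)oxy]octahydro-1H-inden-4-yl 4-methoxybenzoate
Product: 15 (3R,3aR,4S,7aS)-6,7a-dimethyl-3-(propan-2-yl)-3-[(triethylsilyl)oxy]-7-[(trimethylsilyl)oxy]-2,3,3a,4,5,7a-hexahydro-1H-inden-4-yl 4-methoxybenzoate
Conditions: Me3SiOTf, Et3N, CH2Cl2, 0 → 20 °C
Reagents that add atoms: trimethylsilyl trifluoromethanesulfonate, C[Si](C)(C)OS(=O)(=O)C(F)(F)F
Why: Silyl enol ether formation by soft enolisation: C8a is quaternary, so the ketone can only enolise towards C6, which gives the tetrasubstituted C6=C8 enol ether as a single regioisomer and removes the C6 stereocentre.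

Step 11
Reactants: 15 (3R,3aR,4S,7aS)-6,7a-dimethyl-3-(propan-2-yl)-3-[(triethylsilyl)oxy]-7-[(trimethylsilyl)oxy]-2,3,3a,4,5,7a-hexahydro-1H-inden-4-yl 4-methoxybenzoate; 16 diiodomethane
Product: 19 (3R,3aR,4S,8aS)-6,8a-dimethyl-8-oxo-3-(propan-2-yl)-3-[(triethylsilyl)oxy]-1,2,3,3a,4,5,8,8a-octahydroazulen-4-yl 4-methoxybenzoate, via siloxycyclopropane 17 (not isolated), via β-chloro ketone 18 (not isolated)
Conditions: Et2Zn, toluene, 0 → 20 °C; pyridine quench, filtration, solvent exchange; FeCl3, DMF, 0 → 20 °C; NaOAc, MeOH, 50 °C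
Reagents that add atoms: none
Why: Simmons–Smith methylene transfer in the Furukawa modification (zinc carbenoid, concerted butterfly-type transition state) adds C7 across the electron-rich C6=C8 enol ether bond to give the 1-siloxybicyclo[4.1.0]heptane 17, forming C6–C7 and C7–C8 in one event. FeCl3 then oxidises the siloxycyclopropane to a cyclopropyloxy radical whose β-scission breaks the shared C6–C8 bond, because this gives the tertiary C6 radical and releases ring strain; chlorine transfer from a second FeCl3 gives β-chloro ketone 18, and acetate promotes E1cB loss of HCl through the C7 enolate to the conjugated C6=C7 enone. The closest known reaction type is the one-carbon ring expansion of cyclic silyl enol ethers through siloxycyclopropanes, as in the conversion of the more substituted enol ether of 2-methylcyclohexanone into 3-methylcyclohept-2-enone. The three-membered ring closes by [2+1] cycloaddition, and the seven-membered ring is not closed but revealed when the zero-atom bridge is cut. No stereocentre is created that persists, since the two cyclopropane centres are transient and C3, C3a, C4 and C8a are not involved. The step needs only regioselectivity: the quaternary C8a allows a single enol ether, tertiary-radical stability decides which cyclopropane bond breaks, and the acidity of the C7 protons next to the ketone steers the elimination into conjugation, while the anisoate and the tertiary triethylsilyl ether are spectators under these non-basic conditions.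

Step 12
Reactants: 19 (3R,3aR,4S,8aS)-6,8a-dimethyl-8-oxo-3-(propan-2-yl)-3-[(triethylsilyl)oxy]-1,2,3,3a,4,5,8,8a-octahydroazulen-4-yl 4-methoxybenzoate
Product: 20 (3R,3aR,4S,8S,8aS)-8-hydroxy-6,8a-dimethyl-3-(propan-2-yl)-3-[(triethylsilyl)oxy]-1,2,3,3a,4,5,8,8a-octahydroazulen-4-yl 4-methoxybenzoate
Conditions: (R)-2-methyl-CBS-oxazaborolidine [(3aR)-1-methyl-3,3-diphenyltetrahydro-1H,3H-pyrrolo[1,2-c][1,3,2]oxazaborole] (cat.), catecholborane, toluene, −78 → −40 °C
Reagents that add atoms: none
Why: Corey–Bakshi–Shibata reduction: with the quaternary C8a as the larger flank, the (R)-oxazaborolidine–borane complex should deliver hydride 1,2 to the face that gives the 8S allylic alcohol (hydroxyl cis to the C8a methyl), the catalyst rather than the flexible seven-membered ring deciding the configuration.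

Step 13
Reactants: 20 (3R,3aR,4S,8S,8aS)-8-hydroxy-6,8a-dimethyl-3-(propan-2-yl)-3-[(triethylsilyl)oxy]-1,2,3,3a,4,5,8,8a-octahydroazulen-4-yl 4-methoxybenzoate
Product: 21 (3R,3aR,4S,8S,8aS)-8-acetoxy-6,8a-dimethyl-3-(propan-2-yl)-3-[(triethylsilyl)oxy]-1,2,3,3a,4,5,8,8a-octahydroazulen-4-yl 4-methoxybenzoate
Conditions: Ac2O, pyridine, DMAP (cat.), CH2Cl2, 20 °C
Reagents that add atoms: acetic anhydride, CC(=O)OC(C)=O
Why: DMAP-catalysed acetylation (nucleophilic acyl substitution) of the only free hydroxyl, the secondary allylic C8–OH, proceeds with retention because the C–O bond is not broken.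

Step 14
Reactants: 21 (3R,3aR,4S,8S,8aS)-8-acetoxy-6,8a-dimethyl-3-(propan-2-yl)-3-[(triethylsilyl)oxy]-1,2,3,3a,4,5,8,8a-octahydroazulen-4-yl 4-methoxybenzoate
Product: 22 (3R,3aR,4S,8S,8aS)-8-acetoxy-3-hydroxy-6,8a-dimethyl-3-(propan-2-yl)-1,2,3,3a,4,5,8,8a-octahydroazulen-4-yl 4-methoxybenzoate (CNP0256979.4)
Conditions: HF·pyridine, THF/pyridine, 0 → 20 °C
Reagents that add atoms: none
Why: Fluoride-induced desilylation (formation of the strong Si–F bond) frees the tertiary C3 alcohol under non-basic conditions that leave the allylic acetate and the anisoate in place.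

Compound list
1 | 7-methyl-1,4-dioxaspiro[4.5]decan-8-one (racemic) | CC1CC2(CCC1=O)OCCO2 | starting material
2 | 7,9-dimethyl-1,4-dioxaspiro[4.5]decan-8-one (cis/trans) | CC1CC2(CC(C)C1=O)OCCO2 | intermediate
3 | (S)-1-phenylethylamine | C[C@H](N)c1ccccc1 | starting material
4 | 4-methylpent-1-en-3-one (isopropyl vinyl ketone) | C=CC(=O)C(C)C | starting material
5 | N-[(1S)-1-phenylethyl] ketimine of 2 (in equilibrium with its secondary enamine) | CC1CC2(CC(C)C1=N[C@@H](C)c3ccccc3)OCCO2 | intermediate
6 | (7S)-7,9-dimethyl-7-(4-methyl-3-oxopentyl)-1,4-dioxaspiro[4.5]decan-8-one | C12(OCCO1)CC(C)C(=O)[C@@](C)(CCC(=O)C(C)C)C2 | intermediate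
7 | (2Z)-1-[(7S)-7,9-dimethyl-8-oxo-1,4-dioxaspiro[4.5]decan-7-yl]-4-methylpent-2-en-3-yl trifluoromethanesulfonate | C12(OCCO1)CC(C)C(=O)[C@@](C)(C/C=C(\OS(=O)(=O)C(F)(F)F)C(C)C)C2 | intermediate
8 | (2Z)-1-[(1S)-1,3-dimethyl-2,5-dioxocyclohexyl]-4-methylpent-2-en-3-yl trifluoromethanesulfonate | O=C1CC(C)C(=O)[C@@](C)(C/C=C(\OS(=O)(=O)C(F)(F)F)C(C)C)C1 | intermediate
9 | (3aR,7aS)-6,7a-dimethyl-3-(propan-2-yl)-3a,5,6,7a-tetrahydro-1H-indene-4,7-dione (cis-fused) | O=C1CC(C)C(=O)[C@@]2(C)CC=C(C(C)C)[C@@H]12 | intermediate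
10 | (3R,3aS,7aS)-3-hydroxy-6,7a-dimethyl-3-(propan-2-yl)hexahydro-1H-indene-4,7-dione | O=C1CC(C)C(=O)[C@@]2(C)CC[C@@](O)(C(C)C)[C@@H]12 | intermediate
11 | (3R,3aR,4S,7aS)-3,4-dihydroxy-6,7a-dimethyl-3-(propan-2-yl)octahydro-7H-inden-7-one | O[C@H]1CC(C)C(=O)[C@@]2(C)CC[C@@](O)(C(C)C)[C@@H]12 | intermediate
12 | 4-methoxybenzoyl chloride | COc1ccc(C(Cl)=O)cc1 | starting material
13 | (3R,3aR,4S,7aS)-3-hydroxy-6,7a-dimethyl-7-oxo-3-(propan-2-yl)octahydro-1H-inden-4-yl 4-methoxybenzoate | COc1ccc(C(=O)O[C@H]2CC(C)C(=O)[C@@]3(C)CC[C@@](O)(C(C)C)[C@@H]23)cc1 | intermediate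
14 | (3R,3aR,4S,7aS)-6,7a-dimethyl-7-oxo-3-(propan-2-yl)-3-[(triethylsilyl)oxy]octahydro-1H-inden-4-yl 4-methoxybenzoate | COc1ccc(C(=O)O[C@H]2CC(C)C(=O)[C@@]3(C)CC[C@@](O[Si](CC)(CC)CC)(C(C)C)[C@@H]23)cc1 | intermediate
15 | (3R,3aR,4S,7aS)-6,7a-dimethyl-3-(propan-2-yl)-3-[(triethylsilyl)oxy]-7-[(trimethylsilyl)oxy]-2,3,3a,4,5,7a-hexahydro-1H-inden-4-yl 4-methoxybenzoate (precursor of the key step) | COc1ccc(C(=O)O[C@H]2CC(C)=C(O[Si](C)(C)C)[C@@]3(C)CC[C@@](O[Si](CC)(CC)CC)(C(C)C)[C@@H]23)cc1 | intermediate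
16 | diiodomethane | ICI | starting material
17 | siloxycyclopropane: methylene adduct of 15 across C6=C8 (the two cyclopropane centres unassigned) | COc1ccc(C(=O)O[C@H]2CC3(C)CC3(O[Si](C)(C)C)[C@@]4(C)CC[C@@](O[Si](CC)(CC)CC)(C(C)C)[C@@H]24)cc1 | intermediate
18 | (3R,3aR,4S,8aS)-6-chloro-6,8a-dimethyl-8-oxo-3-(propan-2-yl)-3-[(triethylsilyl)oxy]decahydroazulen-4-yl 4-methoxybenzoate (C6 epimers) | COc1ccc(C(=O)O[C@H]2CC(C)(Cl)CC(=O)[C@@]3(C)CC[C@@](O[Si](CC)(CC)CC)(C(C)C)[C@@H]23)cc1 | intermediate
19 | (3R,3aR,4S,8aS)-6,8a-dimethyl-8-oxo-3-(propan-2-yl)-3-[(triethylsilyl)oxy]-1,2,3,3a,4,5,8,8a-octahydroazulen-4-yl 4-methoxybenzoate (product of the key step) | COc1ccc(C(=O)O[C@H]2CC(C)=CC(=O)[C@@]3(C)CC[C@@](O[Si](CC)(CC)CC)(C(C)C)[C@@H]23)cc1 | intermediate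
20 | (3R,3aR,4S,8S,8aS)-8-hydroxy-6,8a-dimethyl-3-(propan-2-yl)-3-[(triethylsilyl)oxy]-1,2,3,3a,4,5,8,8a-octahydroazulen-4-yl 4-methoxybenzoate | COc1ccc(C(=O)O[C@H]2CC(C)=C[C@H](O)[C@@]3(C)CC[C@@](O[Si](CC)(CC)CC)(C(C)C)[C@@H]23)cc1 | intermediate
21 | (3R,3aR,4S,8S,8aS)-8-acetoxy-6,8a-dimethyl-3-(propan-2-yl)-3-[(triethylsilyl)oxy]-1,2,3,3a,4,5,8,8a-octahydroazulen-4-yl 4-methoxybenzoate | COc1ccc(C(=O)O[C@H]2CC(C)=C[C@H](OC(C)=O)[C@@]3(C)CC[C@@](O[Si](CC)(CC)CC)(C(C)C)[C@@H]23)cc1 | intermediate
22 | (3R,3aR,4S,8S,8aS)-8-acetoxy-3-hydroxy-6,8a-dimethyl-3-(propan-2-yl)-1,2,3,3a,4,5,8,8a-octahydroazulen-4-yl 4-methoxybenzoate | COc1ccc(C(=O)O[C@H]2CC(C)=C[C@H](OC(C)=O)[C@@]3(C)CC[C@@](O)(C(C)C)[C@@H]23)cc1 | target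

Total step count: 14. Longest linear sequence: 14 steps (1 to 22).

Steps most likely to fail

Step 5. Enolisation may compete at the C6 methine of the C8 ketone and lead to bridging, or the base may move the new β,γ-alkene into conjugation with the C4 ketone and erase C3a. The fallback removes the competing carbonyl and sets out from 7. NaBH4 (MeOH, 0 °C) reduces the C8 ketone to the hydroxy ketal triflate F1. Aqueous acid then frees the C4 ketone to give the hydroxy ketone triflate F2, in which C4 is the only carbonyl. The same palladium-catalysed α-alkenylation can now use only C3a and gives the bicyclic hydroxy ketone F3. Dess–Martin oxidation of the C8 carbinol returns the route at 9.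

Step 6. Oxygen capture at the C3 radical may show poor facial selectivity, the silane may partly reduce the ketones, or the β-hydroxy ketone may dehydrate on handling. The fallback sets out from 9. Dimethyldioxirane should epoxidise the convex α face to the epoxy dione F4. LiBHEt3 opens the oxirane by SN2 attack at the less substituted C2 and reduces both ketones, giving the triol F5 with the tertiary C3 hydroxyl α. Dess–Martin oxidation of the two secondary alcohols rejoins the route at 10.

Step 11. The hindered enol ether may lose its silyl group before methylene transfer, the tetrasubstituted alkene may cyclopropanate slowly, or the iron salt may strip the tertiary silyl ether. The fallback sets out from 14. Lewis-acid-promoted homologation with trimethylsilyldiazomethane (Me3Al, CH2Cl2, −78 °C), in which the less substituted α-carbon C6 migrates, inserts the same CH2 between C8 and C6 and gives the cycloheptanone F6. Its only enolisable side is C7, so silylation (Me3SiOTf, Et3N) gives the enol ether F7. Saegusa–Ito dehydrogenation (Pd(OAc)2, MeCN) introduces the C6=C7 bond and the route is rejoined at 19.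

Further compounds
F1 | step 5 | (2Z)-1-[(7S)-8-hydroxy-7,9-dimethyl-1,4-dioxaspiro[4.5]decan-7-yl]-4-methylpent-2-en-3-yl trifluoromethanesulfonate (carbinol epimers) | C12(OCCO1)CC(C)C(O)[C@@](C)(C/C=C(\OS(=O)(=O)C(F)(F)F)C(C)C)C2
F2 | step 5 | (2Z)-1-[(1S)-2-hydroxy-1,3-dimethyl-5-oxocyclohexyl]-4-methylpent-2-en-3-yl trifluoromethanesulfonate | O=C1CC(C)C(O)[C@@](C)(C/C=C(\OS(=O)(=O)C(F)(F)F)C(C)C)C1
F3 | step 5 | (3aR,7aS)-7-hydroxy-6,7a-dimethyl-3-(propan-2-yl)-1,3a,5,6,7,7a-hexahydro-4H-inden-4-one | O=C1CC(C)C(O)[C@@]2(C)CC=C(C(C)C)[C@@H]12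
F4 | step 6 | 2,3-epoxide of 9 with the oxirane on the α face (cis to C3a–H and the C7a methyl) | O=C1CC(C)C(=O)[C@@]2(C)C[C@@H]3O[C@]3(C(C)C)[C@@H]12
F5 | step 6 | (3R,3aR,7aS)-6,7a-dimethyl-3-(propan-2-yl)octahydro-1H-indene-3,4,7-triol (secondary carbinol epimers) | OC1CC(C)C(O)[C@@]2(C)CC[C@@](O)(C(C)C)[C@@H]12
F6 | step 11 | (3R,3aR,4S,8aS)-6,8a-dimethyl-8-oxo-3-(propan-2-yl)-3-[(triethylsilyl)oxy]decahydroazulen-4-yl 4-methoxybenzoate (C6 epimers) | COc1ccc(C(=O)O[C@H]2CC(C)CC(=O)[C@@]3(C)CC[C@@](O[Si](CC)(CC)CC)(C(C)C)[C@@H]23)cc1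
F7 | step 11 | (3R,3aR,4S,8aS)-6,8a-dimethyl-3-(propan-2-yl)-3-[(triethylsilyl)oxy]-8-[(trimethylsilyl)oxy]-1,2,3,3a,4,5,6,8a-octahydroazulen-4-yl 4-methoxybenzoate | COc1ccc(C(=O)O[C@H]2CC(C)C=C(O[Si](C)(C)C)[C@@]3(C)CC[C@@](O[Si](CC)(CC)CC)(C(C)C)[C@@H]23)cc1
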